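**Plan**
- Retrosynthesis first restores the four phenols as methyl ethers and places a carboxyl group on the one carbon of ring A and of ring D that lies between the C–OH carbon and the bridge-bearing carbon.
- It then cuts both ArCH2–CH2Ar bridge bonds (A–B and C–D) between the two CH2 carbons, and last the diaryl ether C–O bond between rings B and C.
- Enabling feature: in rings A and D the carbon flanked by C–OH and the bridge carbon carries only H in the target. Each ring is therefore a 6-methylsalicylate in disguise: the ester acidifies the ortho methyl (the future bridge CH2), traps the aldehyde adduct as a lactone and finally leaves as CO2.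
- Forward order: B–O–C ether by SNAr; both bridge C–C bonds and two temporary six-membered lactone rings in one twofold toluate-anion operation; lactone hydrogenolysis; loss of two CO2; global O-demethylation.
- Stereochemistry: the target is achiral. The two lactone C3 centres made in the key step are uncontrolled and are erased as CH2 in the following step.

Key step: step 2

Remark on the chemistry: compounds 1, 2 and 4 are taken as purchased; commercial LiN(iPr)2 solution is used.

**Step 1**
Reactants: 1 3-hydroxy-4,5-dimethoxybenzaldehyde; 2 4-fluorobenzaldehyde
Product: 3 3-(4-formylphenoxy)-4,5-dimethoxybenzaldehyde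
Conditions: K2CO3, DMF, 130 °C
Reagents that add atoms: none
Why: Nucleophilic aromatic substitution (SNAr), in which the para-formyl group activates the C–F bond of 2 towards the phenoxide of 1, a standard entry to diaryl ethers of the bis(bibenzyl) class.

**Step 2**
Reactants: 3 3-(4-formylphenoxy)-4,5-dimethoxybenzaldehyde; 4 ethyl 2-methoxy-6-methylbenzoate (2.6 equiv)
Product: 7 8-methoxy-3-{4-[2,3-dimethoxy-5-(8-methoxy-1-oxoisochroman-3-yl)phenoxy]phenyl}isochroman-1-one (bis-lactone; both C3 centres unassigned; diastereomer mixture), via lithiated toluate 5 (not isolated), via dilithium bis-alkoxide diester 6 (not isolated)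
Conditions: LiN(iPr)2 (LDA, 2.5 equiv), THF, −78 °C; then 3 in THF, −78 °C to 0 °C; 1 M HCl
Reagents that add atoms: none
Why: LiN(iPr)2 removes a proton from the methyl group ortho to the ester of 4 (lateral lithiation) to give the ester-stabilised benzylic anion 5, which adds 1,2 to each of the two non-enolisable aldehydes of 3; in dialkoxide 6 each alkoxide then attacks the neighbouring ethyl ester and expels ethoxide. The closest known reaction type is the toluate-anion aldol–lactonisation that converts ortho-toluate esters and aromatic aldehydes into 3-aryl-3,4-dihydroisocoumarins. Each of the two six-membered lactone rings closes by 6-exo-trig acyl substitution at the ester carbonyl. The two new stereocentres (C3 of each lactone) form without any controlling element, as a diastereomer mixture, which is harmless because both become CH2 in step 3. The step needs benzylic deprotonation rather than attack of the amide base or of 5 on the ester, and addition to both aldehydes; the ortho ester (acidification), the methoxy and methyl groups flanking the ester (shielding), the temperature of −78 °C, a slight deficit of base relative to 4 and an excess of 5 over the aldehyde groups should secure this.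

**Step 3**
Reactants: 7 bis-lactone (diastereomer mixture)
Product: 8 2-[2-(4-{5-[2-(2-carboxy-3-methoxyphenyl)ethyl]-2,3-dimethoxyphenoxy}phenyl)ethyl]-6-methoxybenzoic acid (diacid)
Conditions: H2 (4 atm), 10% Pd/C, AcOH, cat. HClO4, 50 °C
Reagents that add atoms: none
Why: Hydrogenolysis of a benzylic ester C–O bond (benzyl-ester-type cleavage), since each lactone C3–O bond is benzylic to an aryl ring carrying a para oxygen donor, so acid-assisted cleavage on palladium should give the CH2–CH2 bridges, free both carboxylic acids and remove both stereocentres.

**Step 4**
Reactants: 8 diacid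
Product: 9 1,2-dimethoxy-5-[2-(3-methoxyphenyl)ethyl]-3-{4-[2-(3-methoxyphenyl)ethyl]phenoxy}benzene (perrottetin F tetramethyl ether)
Conditions: Ag2CO3 (20 mol%), AcOH (10 mol%), DMSO, 120 °C
Reagents that add atoms: none
Why: Silver-catalysed protodecarboxylation of ortho-substituted benzoic acids, favoured here because each carboxyl group sits between a methoxy group and an alkyl chain, which twists the carboxylate out of the ring plane and eases CO2 extrusion and protonation of the aryl–silver intermediate.

**Step 5**
Reactants: 9 perrottetin F tetramethyl ether
Product: 10 perrottetin F, 5-[2-(3-hydroxyphenyl)ethyl]-3-{4-[2-(3-hydroxyphenyl)ethyl]phenoxy}benzene-1,2-diol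
Conditions: BBr3, CH2Cl2, −78 °C to rt; then H2O
Reagents that add atoms: none
Why: Lewis acid cleavage of aryl methyl ethers with BBr3 (O–B complexation followed by bromide attack on the methyl carbon) should free all four phenols, while the diaryl ether offers no alkyl carbon for attack and stays intact.

**Compound list**
1 | 3-hydroxy-4,5-dimethoxybenzaldehyde | COc1cc(C=O)cc(O)c1OC | starting material
2 | 4-fluorobenzaldehyde | O=Cc1ccc(F)cc1 | starting material
3 | 3-(4-formylphenoxy)-4,5-dimethoxybenzaldehyde | COc1cc(C=O)cc(Oc2ccc(C=O)cc2)c1OC | intermediate
4 | ethyl 2-methoxy-6-methylbenzoate | CCOC(=O)c1c(C)cccc1OC | starting material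
5 | ethyl 2-(lithiomethyl)-6-methoxybenzoate (lithiated toluate, formed in the flask) | CCOC(=O)c1c(C[Li])cccc1OC | intermediate
6 | dilithium bis-alkoxide of the twofold aldehyde adduct, both ethyl esters intact (formed in the flask, carbinol centres unassigned) | COc1cc(C([O-])Cc2cccc(OC)c2C(=O)OCC)cc(Oc2ccc(C([O-])Cc3cccc(OC)c3C(=O)OCC)cc2)c1OC.[Li+].[Li+] | intermediate
7 | bis-lactone: two 8-methoxy-3,4-dihydroisocoumarin units joined through C3 to ring C and to the para position of ring B of the diaryl ether (both C3 centres unassigned, diastereomer mixture) | COc1cc(C2Cc3cccc(OC)c3C(=O)O2)cc(Oc2ccc(C3Cc4cccc(OC)c4C(=O)O3)cc2)c1OC | intermediate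
8 | 2-[2-(4-{5-[2-(2-carboxy-3-methoxyphenyl)ethyl]-2,3-dimethoxyphenoxy}phenyl)ethyl]-6-methoxybenzoic acid | COc1cc(CCc2cccc(OC)c2C(=O)O)cc(Oc2ccc(CCc3cccc(OC)c3C(=O)O)cc2)c1OC | intermediate
9 | perrottetin F tetramethyl ether | COc1cc(CCc2cccc(OC)c2)cc(Oc2ccc(CCc3cccc(OC)c3)cc2)c1OC | intermediate
10 | perrottetin F | Oc1cccc(CCc2ccc(Oc3cc(CCc4cccc(O)c4)cc(O)c3O)cc2)c1 | target

**Step count**
Total steps: 5. Longest linear sequence: 5 steps (1 → 3 → 7 → 8 → 9 → 10).

**Steps most likely to fail**

Step 2. The lithiated ester may condense with unreacted 4 (Claisen-type self-condensation), only one aldehyde may react, or the adduct may stop at the hydroxy ester. Fallback, setting out from 4 and returning at 7: 4 is saponified (KOH, aqueous EtOH, reflux) to 2-methoxy-6-methylbenzoic acid F1. F1 is converted with LiN(iPr)2 (2.1 equiv per acid, THF, −78 °C to 0 °C) into the dilithio carboxylate–benzyl dianion F2, whose carboxylate cannot be attacked by another anion. F2 is added to 3, and acidic work-up should give the bis(hydroxy acid) F3. Heating F3 with TsOH in toluene with removal of water should close both lactones to 7.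

Step 3. Cleavage of the secondary benzylic C–O bonds may be sluggish, leaving one lactone intact. Fallback, setting out from 7 and returning at 8: treatment of 7 with KOtBu in THF should deprotonate each C4 position (a toluate-type benzylic site) and expel the carboxylate in an E1cB ring opening. This gives the (E,E)-bis(stilbene) dicarboxylic acid F4, whose two alkenes are then hydrogenated under mild conditions (H2, 1 atm, 10% Pd/C, EtOAc–MeOH) to 8.

Step 4. Decarboxylation may stall after loss of only one CO2, or not start if the carboxylates bind silver poorly. Fallback, setting out from 8 and returning at 10: 8 is first demethylated with BBr3 (CH2Cl2, −78 °C to rt) to the tetrahydroxy diacid F5, a bis(6-alkylsalicylic acid). Heating F5 in degassed quinoline at 200 °C under argon should then decarboxylate both salicylic acids thermally through their keto tautomers and give 10 directly, bypassing 9.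

**Further compounds**
F1 | step 2 | 2-methoxy-6-methylbenzoic acid | COc1cccc(C)c1C(=O)O
F2 | step 2 | lithium 2-(lithiomethyl)-6-methoxybenzoate (dianion of F1) | COc1cccc(C[Li])c1C(=O)[O-].[Li+]
F3 | step 2 | bis(hydroxy acid), the ring-opened form of 7 (carbinol centres unassigned) | COc1cc(C(O)Cc2cccc(OC)c2C(=O)O)cc(Oc2ccc(C(O)Cc3cccc(OC)c3C(=O)O)cc2)c1OC
F4 | step 3 | (E,E)-bis(stilbene) dicarboxylic acid | COc1cc(/C=C/c2cccc(OC)c2C(=O)O)cc(Oc2ccc(/C=C/c3cccc(OC)c3C(=O)O)cc2)c1OC
F5 | step 4 | tetrahydroxy diacid (bis-salicylic acid) | O=C(O)c1c(O)cccc1CCc1ccc(Oc2cc(CCc3cccc(O)c3C(=O)O)cc(O)c2O)cc1
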